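**Retrosynthetic overview**
1. The strategy rests on the C2–C3–C4 segment of the pyranone (ring C): a three-carbon bridge oxygenated at C2 and C4 that joins C4a of the benzo ring (ring A) to the C33 chain, with C4a flanked by the oxygen-bearing carbons C5 and C8a.
2. Ring C is opened first: O1–C2 is cut and the C2/C4 dioxygenation is carried as a 3-aryl-5-alkylisoxazole, to be unmasked by N–O hydrogenolysis and closed by acid with loss of NH3.
3. The isoxazole is cut by retro-[3+2] (C4–C3 and O–C2 bonds) into 4-methoxy-2,6-bis(methoxymethoxy)benzonitrile oxide and pentatriacont-1-yne.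
4. The nitrile oxide comes from 5-methoxyresorcinol (bis-MOM ether, lithiation between the acetal oxygens, formylation, oxime, oxidation); the alkyne from a C22 + C11 Grignard coupling, bromination, silylacetylide alkylation and desilylation.
5. Ring order: ring A is bought, the isoxazole is formed in step 9, ring C in step 11.

Key step: step 9

Assumption: the side chain is read from the SMILES as the unbranched C33 (tritriacontyl) group and the target has no stereocentre; the only stereo-descriptors in the route are the C=N and C=C geometries of 5 and 18, which are lost again.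

Step 1
Reactants: 1 5-methoxyresorcinol
Product: 2 1-methoxy-3,5-bis(methoxymethoxy)benzene
Conditions: NaH (2.4 equiv), MOMCl (2.4 equiv), DMF, 0 °C → rt
Reagents that add atoms: chloromethyl methyl ether (MOMCl), COCCl
Why: Williamson O-alkylation of both phenoxides by the hard chloromethyl ether should give the bis-acetal, whose OMOM groups later direct the metalation and fall off in the final acid step.

Step 2
Reactants: 2 1-methoxy-3,5-bis(methoxymethoxy)benzene
Product: 4 4-methoxy-2,6-bis(methoxymethoxy)benzaldehyde, via the aryllithium 3 (not isolated)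
Conditions: n-BuLi, TMEDA, THF, 0 °C; DMF, 0 °C → rt; H2O
Reagents that add atoms: N,N-dimethylformamide, CN(C)C=O
Why: Directed ortho-metalation should take place at C4–H of 2, the position chelated by two OMOM groups (stronger directors than OMe), and formylation of the aryllithium by DMF then gives the aldehyde.

Step 3
Reactants: 4 4-methoxy-2,6-bis(methoxymethoxy)benzaldehyde
Product: 5 (E)-4-methoxy-2,6-bis(methoxymethoxy)benzaldehyde oxime
Conditions: NH2OH·HCl, NaOAc, EtOH/H2O, rt
Reagents that add atoms: hydroxylamine hydrochloride, NO.Cl
Why: Oxime condensation in an acetate buffer leaves the acetals intact and should give the thermodynamically preferred E-oxime, whose geometry is lost in the next step.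

Step 4
Reactants: 5 (E)-4-methoxy-2,6-bis(methoxymethoxy)benzaldehyde oxime
Product: 6 4-methoxy-2,6-bis(methoxymethoxy)benzonitrile oxide
Conditions: PhI(OAc)2 (1.1 equiv), MeOH, 0 °C
Reagents that add atoms: none
Why: Oxidative dehydrogenation of the aldoxime by the trivalent iodine reagent (ligand exchange at iodine, then loss of iodobenzene) is halogen-free, so the electron-rich ring is not halogenated, and the two ortho OMOM groups should make the nitrile oxide persistent enough to isolate.

Step 5
Reactants: 7 1-bromodocosane; 8 11-bromoundecan-1-ol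
Product: 11 tritriacontan-1-ol, via docosylmagnesium bromide 9 (not isolated), via the chloromagnesium alkoxide 10 (not isolated)
Conditions: 7, Mg, THF, 50 °C; 8, MeMgCl (1.0 equiv), THF, 0 °C; combine, Li2CuCl4 (3 mol%), 0 °C → rt; 1 M HCl
Reagents that add atoms: none
Why: Copper-catalysed sp3–sp3 cross-coupling of a primary Grignard reagent with a primary bromide (Kochi coupling) should join C22 and C11, the hydroxyl being masked as its magnesium alkoxide by the sacrificial MeMgCl.

Step 6
Reactants: 11 tritriacontan-1-ol
Product: 12 1-bromotritriacontane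
Conditions: CBr4, PPh3, THF/CH2Cl2, 0 → 40 °C
Reagents that add atoms: carbon tetrabromide, BrC(Br)(Br)Br
Why: The Appel reaction converts the primary alcohol into the bromide by SN2 displacement of the alkoxyphosphonium under neutral conditions that keep the waxy substrate in solution.

Step 7
Reactants: 12 1-bromotritriacontane; 13 ethynyltrimethylsilane
Product: 15 trimethyl(pentatriacont-1-yn-1-yl)silane, via lithium (trimethylsilyl)acetylide 14 (not isolated)
Conditions: 13, n-BuLi, THF, −78 °C; 12, DMPU, −20 → 45 °C
Reagents that add atoms: none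
Why: SN2 alkylation of the lithium acetylide by the primary bromide in THF/DMPU should give the silyl alkyne, the silyl cap preventing double alkylation and alkyne isomerisation.

Step 8
Reactants: 15 trimethyl(pentatriacont-1-yn-1-yl)silane
Product: 16 pentatriacont-1-yne
Conditions: K2CO3 (0.2 equiv), MeOH/THF, 40 °C
Reagents that add atoms: none
Why: Base-catalysed methanolysis of the C(sp)–Si bond (protodesilylation) should release the terminal alkyne without touching the saturated chain.

Step 9
Reactants: 6 4-methoxy-2,6-bis(methoxymethoxy)benzonitrile oxide; 16 pentatriacont-1-yne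
Product: 17 3-[4-methoxy-2,6-bis(methoxymethoxy)phenyl]-5-tritriacontylisoxazole
Conditions: 6 (1.3 equiv), toluene (about 0.5 M), 80 °C
Reagents that add atoms: none
Why: Concerted, asynchronous 1,3-dipolar (Huisgen) cycloaddition: the nitrile oxide carbon of 6 bonds to the terminal carbon of 16 and the nitrile oxide oxygen to the internal carbon, so the future C4–C3 bond and the O–C2 bond of the masked diketone form in one event. The closest known reaction type is the thermal addition of persistent 2,6-disubstituted aryl nitrile oxides (mesityl or 2,6-dialkoxyphenyl) to terminal alkynes, which gives 3-aryl-5-alkylisoxazoles. The isoxazole ring is closed intermolecularly as a [3+2] ring formation in which both new ring bonds form in the same step, and no oxidation is needed for aromaticity because the dipolarophile is an alkyne. No stereocentre is created. The step needs 3,5- over 3,4-regioselectivity, which the substrate secures through the larger frontier-orbital coefficient and lower steric demand at the unsubstituted alkyne carbon, reinforced by the bulky di-ortho-substituted aryl group staying away from the C33 chain. It also needs the dipole to outlast a slow, unactivated dipolarophile, which the two ortho OMOM groups secure by shielding the CNO carbon against dimerisation to the furoxan.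

Step 10
Reactants: 17 3-[4-methoxy-2,6-bis(methoxymethoxy)phenyl]-5-tritriacontylisoxazole
Product: 18 (Z)-1-amino-1-[4-methoxy-2,6-bis(methoxymethoxy)phenyl]hexatriacont-1-en-3-one
Conditions: H2 (1 atm), Raney Ni, THF/EtOH, rt
Reagents that add atoms: none
Why: Hydrogenolysis of the weak isoxazole N–O bond over Raney Ni should stop at the β-amino enone, a vinylogous amide held in the Z form by an N–H···O=C hydrogen bond, while aryl ethers and acetals are inert.

Step 11
Reactants: 18 (Z)-1-amino-1-[4-methoxy-2,6-bis(methoxymethoxy)phenyl]hexatriacont-1-en-3-one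
Product: 19 5-hydroxy-7-methoxy-2-tritriacontyl-4H-chromen-4-one (target)
Conditions: 3 M HCl (aq), MeOH/THF, 60 °C
Reagents that add atoms: water, O
Why: Acid should remove both MOM acetals and hydrolyse the enamine carbon to the C4 carbonyl, and either of the two equivalent phenols then closes the six-membered pyranone at the chain carbonyl by cyclodehydration (the last stage of a Baker–Venkataraman-type chromone synthesis), leaving the chelated 5-OH and the 7-OMe.

**Compound list**
1 | 5-methoxyresorcinol | COc1cc(O)cc(O)c1 | starting material
2 | 1-methoxy-3,5-bis(methoxymethoxy)benzene | COCOc1cc(OC)cc(OCOC)c1 | intermediate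
3 | [4-methoxy-2,6-bis(methoxymethoxy)phenyl]lithium | [Li]c1c(OCOC)cc(OC)cc1OCOC | intermediate (not isolated)
4 | 4-methoxy-2,6-bis(methoxymethoxy)benzaldehyde | COCOc1cc(OC)cc(OCOC)c1C=O | intermediate
5 | (E)-4-methoxy-2,6-bis(methoxymethoxy)benzaldehyde oxime | COCOc1cc(OC)cc(OCOC)c1/C=N/O | intermediate
6 | 4-methoxy-2,6-bis(methoxymethoxy)benzonitrile oxide | COCOc1cc(OC)cc(OCOC)c1C#[N+][O-] | intermediate
7 | 1-bromodocosane | CCCCCCCCCCCCCCCCCCCCCCBr | starting material
8 | 11-bromoundecan-1-ol | OCCCCCCCCCCCBr | starting material
9 | docosylmagnesium bromide | CCCCCCCCCCCCCCCCCCCCCC[Mg]Br | intermediate (not isolated)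
10 | chloromagnesium 11-bromoundecan-1-olate | BrCCCCCCCCCCCO[Mg]Cl | intermediate (not isolated)
11 | tritriacontan-1-ol | CCCCCCCCCCCCCCCCCCCCCCCCCCCCCCCCCO | intermediate
12 | 1-bromotritriacontane | CCCCCCCCCCCCCCCCCCCCCCCCCCCCCCCCCBr | intermediate
13 | ethynyltrimethylsilane | C#C[Si](C)(C)C | starting material
14 | lithium (trimethylsilyl)acetylide | [Li]C#C[Si](C)(C)C | intermediate (not isolated)
15 | trimethyl(pentatriacont-1-yn-1-yl)silane | C[Si](C)(C)C#CCCCCCCCCCCCCCCCCCCCCCCCCCCCCCCCCC | intermediate
16 | pentatriacont-1-yne | C#CCCCCCCCCCCCCCCCCCCCCCCCCCCCCCCCCC | intermediate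
17 | 3-[4-methoxy-2,6-bis(methoxymethoxy)phenyl]-5-tritriacontylisoxazole | COCOc1cc(OC)cc(OCOC)c1-c2cc(CCCCCCCCCCCCCCCCCCCCCCCCCCCCCCCCC)on2 | intermediate
18 | (Z)-1-amino-1-[4-methoxy-2,6-bis(methoxymethoxy)phenyl]hexatriacont-1-en-3-one | N/C(=C\C(=O)CCCCCCCCCCCCCCCCCCCCCCCCCCCCCCCCC)c1c(OCOC)cc(OC)cc1OCOC | intermediate
19 | 5-hydroxy-7-methoxy-2-tritriacontyl-4H-chromen-4-one | CCCCCCCCCCCCCCCCCCCCCCCCCCCCCCCCCc1cc(=O)c2c(O)cc(OC)cc2o1 | target

**Totals**
Total step count: 11.
Longest linear sequence: 7 steps (steps 1, 2, 3, 4, 9, 10, 11 from 1; the chain branch, steps 5, 6, 7, 8, 9, 10, 11 from 7 and 8, is equally long).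

**Steps most likely to fail**

Step 9. The addition to an unactivated, waxy alkyne may be slow, so that isomerisation of the nitrile oxide to the isocyanate or slow dimerisation consumes the dipole, and some addition in the 3,4-sense may occur. The fallback makes the same C4–C3 bond by carbonyl addition and sets out from alkyne 16 and aldehyde 4. Alkyne 16 would be deprotonated (n-BuLi, THF, −20 °C) and added to 4 to give the racemic propargylic alcohol 1-[4-methoxy-2,6-bis(methoxymethoxy)phenyl]hexatriacont-2-yn-1-ol F1. MnO2 in CH2Cl2/THF should oxidise it to the ynone 1-[4-methoxy-2,6-bis(methoxymethoxy)phenyl]hexatriacont-2-yn-1-one F2. Conjugate addition of Et2NH (EtOH/THF, rt) should give the enaminone (E)-3-(diethylamino)-1-[4-methoxy-2,6-bis(methoxymethoxy)phenyl]hexatriacont-2-en-1-one F3. Treatment with 3 M HCl in MeOH/THF at 60 °C would then remove both acetals and close the pyranone by addition–elimination with loss of diethylamine, coming back to the route at target 19.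

Step 4. The oxidant may attack the electron-rich ring, the acetals may suffer in the acetic acid that is released, or the nitrile oxide may degrade during isolation. The fallback is a non-oxidative dehydration that sets out from 2. The aryllithium generated as in step 2 would be quenched with CO2 to give 4-methoxy-2,6-bis(methoxymethoxy)benzoic acid F4. Coupling with O-(tert-butyldiphenylsilyl)hydroxylamine (EDC·HCl, HOAt, i-Pr2NEt, CH2Cl2) should give the O-silyl hydroxamate N-[(tert-butyldiphenylsilyl)oxy]-4-methoxy-2,6-bis(methoxymethoxy)benzamide F5. Tf2O and Et3N in CH2Cl2 at −40 → 0 °C would then O-triflate the amide, expel triflate and remove the silyl group, coming back to the route at nitrile oxide 6.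

Step 5. Wurtz-type homocoupling during formation of the C22 Grignard reagent, its precipitation from THF, or reduction and elimination of the bromide instead of cross-coupling may erode the chain coupling. The fallback is a sulfone alkylation that sets out from 7 and 8. Bromide 7 and PhSO2Na in DMF at 80 °C should give (docosane-1-sulfonyl)benzene F6. Its α-lithio derivative (n-BuLi, THF, −78 °C) would be alkylated with the lithium alkoxide of 8 (pre-formed with n-BuLi; THF/DMPU, −78 °C → rt) to give 12-(benzenesulfonyl)tritriacontan-1-ol F7. Reductive desulfonylation with Mg in MeOH/THF at 50 °C then comes back to the route at alcohol 11.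

Further compounds
F1 | step 9 | 1-[4-methoxy-2,6-bis(methoxymethoxy)phenyl]hexatriacont-2-yn-1-ol | COCOc1cc(OC)cc(OCOC)c1C(O)C#CCCCCCCCCCCCCCCCCCCCCCCCCCCCCCCCCC
F2 | step 9 | 1-[4-methoxy-2,6-bis(methoxymethoxy)phenyl]hexatriacont-2-yn-1-one | COCOc1cc(OC)cc(OCOC)c1C(=O)C#CCCCCCCCCCCCCCCCCCCCCCCCCCCCCCCCCC
F3 | step 9 | (E)-3-(diethylamino)-1-[4-methoxy-2,6-bis(methoxymethoxy)phenyl]hexatriacont-2-en-1-one | CCN(CC)/C(CCCCCCCCCCCCCCCCCCCCCCCCCCCCCCCCC)=C/C(=O)c1c(OCOC)cc(OC)cc1OCOC
F4 | step 4 | 4-methoxy-2,6-bis(methoxymethoxy)benzoic acid | COCOc1cc(OC)cc(OCOC)c1C(=O)O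
F5 | step 4 | N-[(tert-butyldiphenylsilyl)oxy]-4-methoxy-2,6-bis(methoxymethoxy)benzamide | COCOc1cc(OC)cc(OCOC)c1C(=O)NO[Si](c2ccccc2)(c3ccccc3)C(C)(C)C
F6 | step 5 | (docosane-1-sulfonyl)benzene | O=S(=O)(c1ccccc1)CCCCCCCCCCCCCCCCCCCCCC
F7 | step 5 | 12-(benzenesulfonyl)tritriacontan-1-ol | OCCCCCCCCCCCC(S(=O)(=O)c1ccccc1)CCCCCCCCCCCCCCCCCCCCC
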